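**Plan**

- Retrosynthesis: the C1 carboxyl group of ring A goes back to a protected hydroxymethyl group and the C2 methoxy group to a phenol. Ring A is then cut at C1–C2, C5–C6 and C2–C3, leaving a 4-substituted cyclobutenone (C2 to C5 plus the side chain) and an aryl alkynyl ether of ring B (C1, C6 and the ether oxygen).
- Enabling feature: in ring A the carboxyl carbon C1 lies between two oxygen-bearing carbons, C2 (OMe) and C6 (O–ring B), the carbinol chain is on C3 next to C2, and C4 and C5 carry hydrogen. This is the substitution pattern that a vinylketene and an ynol ether assemble.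
- Forward: the chain fragment is made from methyl 5-methyl-3-oxohexanoate (five steps to the cyclobutenone). Ring B is made from creosol (eight steps to the ynol ether, the ether oxygen being tied to the alkyne through trichloroethylene). Heating the two builds ring A in one step, already joined to ring B, so the hindered diaryl ether is never made by aryl C–O coupling.
- Endgame: O-methylation, unmasking and oxidation of the C1 carbon to the acid, then removal of the benzyl and silyl groups.
- Stereochemistry: the only stereocentre (S, benzylic carbinol) comes from Noyori hydrogenation of the β-keto ester with the (S)-BINAP ruthenium catalyst. It is carried as a silyl ether that takes part in no later bond formation.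

Key step: step 14

Remark on the chemistry: the cyclobutenone is taken as the mixture of epimers at its ring sp3 carbon, which should be of no consequence because this carbon becomes aromatic; it is made directly before the benzannulation.
Abbreviations: TBS = tert-butyldimethylsilyl, PMB = 4-methoxybenzyl, Bn = benzyl. Ring A numbering: C1 carboxyl carbon, C2 methoxy, C3 carbinol chain, C6 aryloxy.

**Route**

Step 1
Reactants: 1 methyl 5-methyl-3-oxohexanoate
Product: 2 methyl (3S)-3-hydroxy-5-methylhexanoate
Conditions: H2 (50 atm), RuCl2[(S)-BINAP] (cat.), MeOH, 50 °C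
Reagents that add atoms: none
Why: Noyori asymmetric hydrogenation of a β-keto ester, in which the ester carbonyl chelates ruthenium and the (S)-BINAP ligand lets hydride reach only one face of the ketone, setting the 3S carbinol centre.

Step 2
Reactants: 2 methyl (3S)-3-hydroxy-5-methylhexanoate
Product: 3 methyl (3S)-3-(TBSO)-5-methylhexanoate
Conditions: TBSCl, imidazole, DMF, rt
Reagents that add atoms: tert-butyldimethylsilyl chloride, CC(C)(C)[Si](C)(C)Cl
Why: Standard silylation of a secondary alcohol, giving an ether that should survive base, hydride, heat and oxidants up to the last step.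

Step 3
Reactants: 3 methyl (3S)-3-(TBSO)-5-methylhexanoate
Product: 4 (3S)-3-(TBSO)-5-methylhexanoic acid
Conditions: LiOH·H2O, THF/MeOH/H2O, 0 °C to rt; then 1 M HCl to pH 4
Reagents that add atoms: lithium hydroxide, [Li+].[OH-]
Why: Saponification of the methyl ester under mild conditions that should leave the secondary TBS ether and the β-stereocentre untouched.

Step 4
Reactants: 4 (3S)-3-(TBSO)-5-methylhexanoic acid; 5 ethoxyacetylene
Product: 8 3-ethoxy-4-[(1S)-3-methyl-1-(TBSO)butyl]cyclobut-2-en-1-one (both epimers at the ring sp3 carbon), via acid chloride 6 (not isolated), via silyloxy ketene 7 (not isolated)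
Conditions: (COCl)2, DMF (cat.), CH2Cl2, 0 °C to rt, concentrate; then 5 (3 equiv), Et3N (slow addition), CH2Cl2, 0 °C to rt
Reagents that add atoms: none
Why: Triethylamine dehydrochlorinates acid chloride 6 to monosubstituted ketene 7, which is trapped in a thermal ketene–alkyne [2+2] cycloaddition whose polarity (ketene carbonyl carbon to the unsubstituted alkyne carbon) places the ethoxy-bearing carbon next to the ring carbon that carries the side chain.

Step 5
Reactants: 8 3-ethoxy-4-[(1S)-3-methyl-1-(TBSO)butyl]cyclobut-2-en-1-one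
Product: 10 4-[(1S)-3-methyl-1-(TBSO)butyl]cyclobut-2-en-1-one, via cyclobutenol 9 (not isolated)
Conditions: i-Bu2AlH (DIBAL-H), CH2Cl2, −78 °C; then 0.5 M aq. HCl, THF, 0 °C, brief
Reagents that add atoms: water, O
Why: 1,2-Reduction of the vinylogous ester to allylic alcohol 9, then acid hydrolysis of the enol ether with loss of water (Stork–Danheiser type carbonyl transposition), should move the carbonyl next to the substituted sp3 carbon.

Step 6
Reactants: 11 creosol (2-methoxy-4-methylphenol)
Product: 13 2-hydroxy-3-methoxy-5-methylbenzaldehyde, via hydroxymethylphenol 12 (not isolated)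
Conditions: MgCl2, Et3N, (CH2O)n, MeCN, reflux
Reagents that add atoms: paraformaldehyde (as formaldehyde), C=O
Why: Magnesium-mediated ortho-formylation of a phenol (Casnati–Skattebøl), in which the magnesium phenoxide adds formaldehyde at the only free ortho position to give 12, which a second equivalent of formaldehyde oxidises in the flask.

Step 7
Reactants: 13 2-hydroxy-3-methoxy-5-methylbenzaldehyde
Product: 14 2,3-dihydroxy-5-methylbenzaldehyde
Conditions: BBr3, CH2Cl2, −78 to 0 °C; then H2O
Reagents that add atoms: none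
Why: Lewis-acid cleavage of an aryl methyl ether with BBr3, done here because a methyl ether on ring B could not be removed selectively beside the ring A methoxy group at the end.

Step 8
Reactants: 14 2,3-dihydroxy-5-methylbenzaldehyde
Product: 16 3-(benzyloxy)-2-hydroxy-5-methylbenzaldehyde, via disodium dianion 15 (not isolated)
Conditions: NaH (2.2 equiv), DMSO, rt; BnBr (1.0 equiv), rt; aq. HCl
Reagents that add atoms: benzyl bromide, BrCc1ccccc1
Why: Regioselective Williamson alkylation through dianion 15, in which the 2-phenoxide is conjugated with and chelated to the formyl group, so the more nucleophilic 3-phenoxide should take the single equivalent of benzyl bromide.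

Step 9
Reactants: 16 3-(benzyloxy)-2-hydroxy-5-methylbenzaldehyde; 17 trichloroethylene
Product: 19 3-(benzyloxy)-2-{[(E)-1,2-dichloroethenyl]oxy}-5-methylbenzaldehyde, via dichloroacetylene 18 (not isolated)
Conditions: 17 (2 equiv), K2CO3, DMF, 70 °C
Reagents that add atoms: none
Why: Base-mediated O-vinylation of a phenol, in which potassium carbonate turns trichloroethylene into dichloroacetylene 18 and the phenoxide adds to it in anti fashion to give the (E)-1,2-dichlorovinyl ether, the known precursor of ynol ethers.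

Step 10
Reactants: 19 3-(benzyloxy)-2-{[(E)-1,2-dichloroethenyl]oxy}-5-methylbenzaldehyde
Product: 20 [3-(benzyloxy)-2-{[(E)-1,2-dichloroethenyl]oxy}-5-methylphenyl]methanol
Conditions: NaBH4, MeOH/THF, 0 °C
Reagents that add atoms: none
Why: Borohydride reduction of the aryl aldehyde to the benzylic alcohol, to which the dichlorovinyl and benzyl ethers are inert.

Step 11
Reactants: 20 [3-(benzyloxy)-2-{[(E)-1,2-dichloroethenyl]oxy}-5-methylphenyl]methanol
Product: 21 TBS ether of 20, 1-(benzyloxy)-2-{[(E)-1,2-dichloroethenyl]oxy}-5-methyl-3-[(TBSO)methyl]benzene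
Conditions: TBSCl, imidazole, DMF, rt
Reagents that add atoms: tert-butyldimethylsilyl chloride, CC(C)(C)[Si](C)(C)Cl
Why: Silylation of the primary benzylic alcohol, needed before the organolithium step.

Step 12
Reactants: 21 1-(benzyloxy)-2-{[(E)-1,2-dichloroethenyl]oxy}-5-methyl-3-[(TBSO)methyl]benzene
Product: 24 3-{2-(benzyloxy)-4-methyl-6-[(TBSO)methyl]phenoxy}prop-2-yn-1-ol, via aryl chloroethynyl ether 22 (not isolated), via lithium aryloxyacetylide 23 (not isolated)
Conditions: n-BuLi (2.2 equiv), THF, −78 to −40 °C; (CH2O)n, −78 °C to rt; aq. NH4Cl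
Reagents that add atoms: paraformaldehyde (as formaldehyde), C=O
Why: n-Butyllithium first eliminates HCl to chloroalkyne 22 and then exchanges chlorine for lithium to give acetylide 23, which adds to formaldehyde (hydroxymethylation of a lithium acetylide).

Step 13
Reactants: 24 3-{2-(benzyloxy)-4-methyl-6-[(TBSO)methyl]phenoxy}prop-2-yn-1-ol
Product: 25 ring B aryl 3-(PMBO)prop-1-ynyl ether, 1-(benzyloxy)-2-{[3-(4-methoxybenzyloxy)prop-1-yn-1-yl]oxy}-5-methyl-3-[(TBSO)methyl]benzene
Conditions: NaH, PMBCl, Bu4NI (cat.), THF/DMF, 0 °C to rt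
Reagents that add atoms: 4-methoxybenzyl chloride, COc1ccc(CCl)cc1
Why: Williamson etherification of the propargylic alcohol, which the base-stable ynol ether should tolerate and which gives an ether removable oxidatively beside benzyl and silyl ethers.

Step 14
Reactants: 10 4-[(1S)-3-methyl-1-(TBSO)butyl]cyclobut-2-en-1-one; 25 ring B aryl 3-(PMBO)prop-1-ynyl ether
Product: 30 3-{2-(benzyloxy)-4-methyl-6-[(TBSO)methyl]phenoxy}-2-[(PMBO)methyl]-6-[(1S)-3-methyl-1-(TBSO)butyl]phenol, via vinylketene 26 (not isolated), via vinylcyclobutenone 27 (not isolated), via dienylketene 28 (not isolated), via cyclohexadienone 29 (not isolated)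
Conditions: toluene, 80 °C then 110 °C, 10 in slight excess
Reagents that add atoms: none
Why: Heating should open cyclobutenone 10 by 4π electrocyclic cleavage of its C1–C4 bond to vinylketene 26, whose ketene C=C bond adds to the electron-rich alkyne of 25 in a [2+2] cycloaddition to give 4-vinylcyclobutenone 27. A second 4π opening gives dienylketene 28, which closes ring A by thermal disrotatory 6π electrocyclisation between the ketene carbon and the chain-bearing diene terminus, and the resulting cyclohexa-2,4-dienone 29 tautomerises to phenol 30. The closest known reaction is the Danheiser benzannulation of cyclobutenones with alkynyl ethers, a formal [4+2] annulation that here makes the ring A bonds C1–C2 and C5–C6 in the cycloaddition and C2–C3 in the ring closure. No stereocentre is created: the sp3 ring carbons of 27 and 29 are lost on the way to the arene, both epimers of 10 converge, and the silyloxy-bearing carbon stays outside the reacting π system and keeps its S configuration. The selectivity needed is regiochemical and the polarisation of the ynol ether secures it, since the electrophilic ketene carbonyl carbon bonds to the alkyne carbon remote from oxygen, which puts the CH2OPMB carbon between the new hydroxyl and the aryloxy group. The side chain ends ortho to the hydroxyl on the other side because it sits on the sp3 carbon of 10 that becomes the diene terminus, and outward rotation of this alkyl group in the first ring opening should give the E vinylketene, which has no 1,5-hydrogen shift open to it.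

Step 15
Reactants: 30 3-{2-(benzyloxy)-4-methyl-6-[(TBSO)methyl]phenoxy}-2-[(PMBO)methyl]-6-[(1S)-3-methyl-1-(TBSO)butyl]phenol
Product: 31 methyl ether of 30, 1-{2-(benzyloxy)-4-methyl-6-[(TBSO)methyl]phenoxy}-3-methoxy-2-[(PMBO)methyl]-4-[(1S)-3-methyl-1-(TBSO)butyl]benzene
Conditions: MeI, K2CO3, DMF, rt to 40 °C
Reagents that add atoms: iodomethane, CI
Why: Williamson O-methylation of the only free hydroxyl, where the phenoxide is flanked by two ortho groups but iodomethane is the smallest electrophile.

Step 16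
Reactants: 31 1-{2-(benzyloxy)-4-methyl-6-[(TBSO)methyl]phenoxy}-3-methoxy-2-[(PMBO)methyl]-4-[(1S)-3-methyl-1-(TBSO)butyl]benzene
Product: 32 {6-{2-(benzyloxy)-4-methyl-6-[(TBSO)methyl]phenoxy}-2-methoxy-3-[(1S)-3-methyl-1-(TBSO)butyl]phenyl}methanol
Conditions: DDQ, CH2Cl2/pH 7 phosphate buffer, 0 °C to rt
Reagents that add atoms: none
Why: Oxidative cleavage of the PMB ether by DDQ (hydride abstraction, then hydrolysis of the oxocarbenium ion) should spare the benzyl and silyl ethers, and any further oxidation of the electron-rich benzylic alcohol would only give aldehyde 33, the product of the next step.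

Step 17
Reactants: 32 {6-{2-(benzyloxy)-4-methyl-6-[(TBSO)methyl]phenoxy}-2-methoxy-3-[(1S)-3-methyl-1-(TBSO)butyl]phenyl}methanol
Product: 33 6-{2-(benzyloxy)-4-methyl-6-[(TBSO)methyl]phenoxy}-2-methoxy-3-[(1S)-3-methyl-1-(TBSO)butyl]benzaldehyde
Conditions: Dess–Martin periodinane, NaHCO3, CH2Cl2, rt
Reagents that add atoms: none
Why: Dess–Martin oxidation of a primary benzylic alcohol to the aldehyde under buffered, non-acidic conditions.

Step 18
Reactants: 33 6-{2-(benzyloxy)-4-methyl-6-[(TBSO)methyl]phenoxy}-2-methoxy-3-[(1S)-3-methyl-1-(TBSO)butyl]benzaldehyde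
Product: 34 6-{2-(benzyloxy)-4-methyl-6-[(TBSO)methyl]phenoxy}-2-methoxy-3-[(1S)-3-methyl-1-(TBSO)butyl]benzoic acid
Conditions: NaClO2, NaH2PO4, 2-methyl-2-butene, t-BuOH/H2O, rt
Reagents that add atoms: sodium chlorite, [Na+].[O-]Cl=O
Why: Pinnick oxidation of the hindered aryl aldehyde to the acid, with 2-methyl-2-butene scavenging hypochlorous acid so that the electron-rich rings are not chlorinated.

Step 19
Reactants: 34 6-{2-(benzyloxy)-4-methyl-6-[(TBSO)methyl]phenoxy}-2-methoxy-3-[(1S)-3-methyl-1-(TBSO)butyl]benzoic acid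
Product: 35 6-{2-hydroxy-4-methyl-6-[(TBSO)methyl]phenoxy}-2-methoxy-3-[(1S)-3-methyl-1-(TBSO)butyl]benzoic acid
Conditions: H2 (1 atm), 10% Pd/C, EtOAc, rt
Reagents that add atoms: none
Why: Hydrogenolysis of the aryl benzyl ether over Pd/C in ethyl acetate, a non-protic solvent in which benzylic silyl ethers should be neither cleaved nor reduced.

Step 20
Reactants: 35 6-{2-hydroxy-4-methyl-6-[(TBSO)methyl]phenoxy}-2-methoxy-3-[(1S)-3-methyl-1-(TBSO)butyl]benzoic acid
Product: 36 6-[2-hydroxy-6-(hydroxymethyl)-4-methylphenoxy]-3-[(1S)-1-hydroxy-3-methylbutyl]-2-methoxybenzoic acid (target)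
Conditions: Bu4NF, AcOH, THF, 0 °C to rt
Reagents that add atoms: none
Why: Fluoride-induced cleavage of both TBS ethers, buffered with acetic acid so that the benzylic carbinol is neither ionised nor epimerised and keeps the S configuration set in step 1.

**Compound list**

1 | methyl 5-methyl-3-oxohexanoate | COC(=O)CC(=O)CC(C)C | starting material
2 | methyl (3S)-3-hydroxy-5-methylhexanoate | COC(=O)C[C@@H](O)CC(C)C | intermediate
3 | methyl (3S)-3-(tert-butyldimethylsilyloxy)-5-methylhexanoate | COC(=O)C[C@@H](O[Si](C)(C)C(C)(C)C)CC(C)C | intermediate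
4 | (3S)-3-(tert-butyldimethylsilyloxy)-5-methylhexanoic acid | OC(=O)C[C@@H](O[Si](C)(C)C(C)(C)C)CC(C)C | intermediate
5 | ethoxyacetylene | CCOC#C | starting material
6 | (3S)-3-(tert-butyldimethylsilyloxy)-5-methylhexanoyl chloride | ClC(=O)C[C@@H](O[Si](C)(C)C(C)(C)C)CC(C)C | intermediate (not isolated)
7 | (3S)-3-(tert-butyldimethylsilyloxy)-5-methylhex-1-en-1-one (ketene) | O=C=C[C@@H](O[Si](C)(C)C(C)(C)C)CC(C)C | intermediate (not isolated)
8 | 3-ethoxy-4-[(1S)-1-(tert-butyldimethylsilyloxy)-3-methylbutyl]cyclobut-2-en-1-one, both epimers at C4 | CCOC1=CC(=O)C1[C@@H](O[Si](C)(C)C(C)(C)C)CC(C)C | intermediate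
9 | 3-ethoxy-4-[(1S)-1-(tert-butyldimethylsilyloxy)-3-methylbutyl]cyclobut-2-en-1-ol | CCOC1=CC(O)C1[C@@H](O[Si](C)(C)C(C)(C)C)CC(C)C | intermediate (not isolated)
10 | 4-[(1S)-1-(tert-butyldimethylsilyloxy)-3-methylbutyl]cyclobut-2-en-1-one, both epimers at C4 | O=C1C=CC1[C@@H](O[Si](C)(C)C(C)(C)C)CC(C)C | intermediate (key-step precursor)
11 | creosol (2-methoxy-4-methylphenol) | COc1cc(C)ccc1O | starting material
12 | 2-(hydroxymethyl)-6-methoxy-4-methylphenol | COc1cc(C)cc(CO)c1O | intermediate (not isolated)
13 | 2-hydroxy-3-methoxy-5-methylbenzaldehyde | COc1cc(C)cc(C=O)c1O | intermediate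
14 | 2,3-dihydroxy-5-methylbenzaldehyde | Cc1cc(O)c(O)c(C=O)c1 | intermediate
15 | disodium 3-formyl-5-methylbenzene-1,2-diolate | Cc1cc([O-])c([O-])c(C=O)c1.[Na+].[Na+] | intermediate (not isolated)
16 | 3-(benzyloxy)-2-hydroxy-5-methylbenzaldehyde | Cc1cc(OCc2ccccc2)c(O)c(C=O)c1 | intermediate
17 | trichloroethylene | ClC=C(Cl)Cl | starting material
18 | dichloroacetylene | ClC#CCl | intermediate (not isolated)
19 | 3-(benzyloxy)-2-{[(E)-1,2-dichloroethenyl]oxy}-5-methylbenzaldehyde | Cc1cc(OCc2ccccc2)c(O/C(Cl)=C\Cl)c(C=O)c1 | intermediate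
20 | [3-(benzyloxy)-2-{[(E)-1,2-dichloroethenyl]oxy}-5-methylphenyl]methanol | Cc1cc(OCc2ccccc2)c(O/C(Cl)=C\Cl)c(CO)c1 | intermediate
21 | 1-(benzyloxy)-2-{[(E)-1,2-dichloroethenyl]oxy}-5-methyl-3-[(tert-butyldimethylsilyloxy)methyl]benzene | Cc1cc(OCc2ccccc2)c(O/C(Cl)=C\Cl)c(CO[Si](C)(C)C(C)(C)C)c1 | intermediate
22 | 1-(benzyloxy)-2-[(chloroethynyl)oxy]-5-methyl-3-[(tert-butyldimethylsilyloxy)methyl]benzene | Cc1cc(OCc2ccccc2)c(OC#CCl)c(CO[Si](C)(C)C(C)(C)C)c1 | intermediate (not isolated)
23 | lithium {2-(benzyloxy)-4-methyl-6-[(tert-butyldimethylsilyloxy)methyl]phenoxy}acetylide | Cc1cc(OCc2ccccc2)c(OC#C[Li])c(CO[Si](C)(C)C(C)(C)C)c1 | intermediate (not isolated)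
24 | 3-{2-(benzyloxy)-4-methyl-6-[(tert-butyldimethylsilyloxy)methyl]phenoxy}prop-2-yn-1-ol | Cc1cc(OCc2ccccc2)c(OC#CCO)c(CO[Si](C)(C)C(C)(C)C)c1 | intermediate
25 | 1-(benzyloxy)-2-{[3-(4-methoxybenzyloxy)prop-1-yn-1-yl]oxy}-5-methyl-3-[(tert-butyldimethylsilyloxy)methyl]benzene | COc1ccc(COCC#COc2c(OCc3ccccc3)cc(C)cc2CO[Si](C)(C)C(C)(C)C)cc1 | intermediate (key-step precursor)
26 | (3E,5S)-5-(tert-butyldimethylsilyloxy)-7-methylocta-1,3-dien-1-one (vinylketene) | O=C=C/C=C/[C@@H](O[Si](C)(C)C(C)(C)C)CC(C)C | intermediate (not isolated)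
27 | 3-(ring B aryloxy)-2-[(4-methoxybenzyloxy)methyl]-4-[(1E,3S)-3-(tert-butyldimethylsilyloxy)-5-methylhex-1-en-1-yl]cyclobut-2-en-1-one, both epimers at C4 | O=C1C(COCc2ccc(OC)cc2)=C(Oc2c(OCc3ccccc3)cc(C)cc2CO[Si](C)(C)C(C)(C)C)C1/C=C/[C@@H](O[Si](C)(C)C(C)(C)C)CC(C)C | intermediate (not isolated)
28 | dienylketene, 3-(ring B aryloxy)-2-[(4-methoxybenzyloxy)methyl]-7-(tert-butyldimethylsilyloxy)-9-methyldeca-1,3,5-trien-1-one, (5E,7S), ketene carbon and C5 cis across C3=C4 | O=C=C(COCc1ccc(OC)cc1)/C(Oc1c(OCc2ccccc2)cc(C)cc1CO[Si](C)(C)C(C)(C)C)=C\C=C\[C@@H](O[Si](C)(C)C(C)(C)C)CC(C)C | intermediate (not isolated)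
29 | 3-(ring B aryloxy)-2-[(4-methoxybenzyloxy)methyl]-6-[(1S)-1-(tert-butyldimethylsilyloxy)-3-methylbutyl]cyclohexa-2,4-dien-1-one, both epimers at C6 | O=C1C(COCc2ccc(OC)cc2)=C(Oc2c(OCc3ccccc3)cc(C)cc2CO[Si](C)(C)C(C)(C)C)C=CC1[C@@H](O[Si](C)(C)C(C)(C)C)CC(C)C | intermediate (not isolated)
30 | 3-{2-(benzyloxy)-4-methyl-6-[(tert-butyldimethylsilyloxy)methyl]phenoxy}-2-[(4-methoxybenzyloxy)methyl]-6-[(1S)-1-(tert-butyldimethylsilyloxy)-3-methylbutyl]phenol | Oc1c([C@@H](O[Si](C)(C)C(C)(C)C)CC(C)C)ccc(Oc2c(OCc3ccccc3)cc(C)cc2CO[Si](C)(C)C(C)(C)C)c1COCc1ccc(OC)cc1 | intermediate (key-step product)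
31 | 1-{2-(benzyloxy)-4-methyl-6-[(tert-butyldimethylsilyloxy)methyl]phenoxy}-3-methoxy-2-[(4-methoxybenzyloxy)methyl]-4-[(1S)-1-(tert-butyldimethylsilyloxy)-3-methylbutyl]benzene | COc1c([C@@H](O[Si](C)(C)C(C)(C)C)CC(C)C)ccc(Oc2c(OCc3ccccc3)cc(C)cc2CO[Si](C)(C)C(C)(C)C)c1COCc1ccc(OC)cc1 | intermediate
32 | {6-{2-(benzyloxy)-4-methyl-6-[(tert-butyldimethylsilyloxy)methyl]phenoxy}-2-methoxy-3-[(1S)-1-(tert-butyldimethylsilyloxy)-3-methylbutyl]phenyl}methanol | COc1c([C@@H](O[Si](C)(C)C(C)(C)C)CC(C)C)ccc(Oc2c(OCc3ccccc3)cc(C)cc2CO[Si](C)(C)C(C)(C)C)c1CO | intermediate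
33 | 6-{2-(benzyloxy)-4-methyl-6-[(tert-butyldimethylsilyloxy)methyl]phenoxy}-2-methoxy-3-[(1S)-1-(tert-butyldimethylsilyloxy)-3-methylbutyl]benzaldehyde | COc1c([C@@H](O[Si](C)(C)C(C)(C)C)CC(C)C)ccc(Oc2c(OCc3ccccc3)cc(C)cc2CO[Si](C)(C)C(C)(C)C)c1C=O | intermediate
34 | 6-{2-(benzyloxy)-4-methyl-6-[(tert-butyldimethylsilyloxy)methyl]phenoxy}-2-methoxy-3-[(1S)-1-(tert-butyldimethylsilyloxy)-3-methylbutyl]benzoic acid | COc1c([C@@H](O[Si](C)(C)C(C)(C)C)CC(C)C)ccc(Oc2c(OCc3ccccc3)cc(C)cc2CO[Si](C)(C)C(C)(C)C)c1C(=O)O | intermediate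
35 | 6-{2-hydroxy-4-methyl-6-[(tert-butyldimethylsilyloxy)methyl]phenoxy}-2-methoxy-3-[(1S)-1-(tert-butyldimethylsilyloxy)-3-methylbutyl]benzoic acid | COc1c([C@@H](O[Si](C)(C)C(C)(C)C)CC(C)C)ccc(Oc2c(O)cc(C)cc2CO[Si](C)(C)C(C)(C)C)c1C(=O)O | intermediate
36 | 6-[2-hydroxy-6-(hydroxymethyl)-4-methylphenoxy]-3-[(1S)-1-hydroxy-3-methylbutyl]-2-methoxybenzoic acid | COc1c([C@@H](O)CC(C)C)ccc(Oc2c(O)cc(C)cc2CO)c1C(=O)O | target

**Step count and risks**

Total step count: 20 (steps 1–5 chain fragment, steps 6–13 ring B fragment, step 14 union, steps 15–20 endgame).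
Longest linear sequence: 15 steps, from creosol 11 through steps 6–13, 14 and 15–20 to target 36.

The three steps most likely to fail:

1. Step 14 (benzannulation). The cyclobutenone, unsubstituted at C2 and C3, may polymerise before it opens. The vinylketene may be lost to dimerisation or to acylation of the product phenol (brief K2CO3/MeOH treatment of the crude would release any such ester). The cycloaddition may be slow because an aryloxy group is a weaker donor than an alkoxy group. The fallback generates the same vinylketene by photochemical Wolff rearrangement at room temperature and needs no cyclobutenone; it sets out from ynol ether 25, which is kept unchanged, and comes back to the route at phenol 30. Commercial methyl (2S)-2-hydroxy-4-methylpentanoate would be silylated (TBSCl, imidazole) to methyl (2S)-2-(tert-butyldimethylsilyloxy)-4-methylpentanoate F1 and reduced (i-Bu2AlH, −78 °C) to (2S)-2-(tert-butyldimethylsilyloxy)-4-methylpentanal F2. Wittig olefination with Ph3P=CHC(O)CH3 should then give (3E,5S)-5-(tert-butyldimethylsilyloxy)-7-methyloct-3-en-2-one F3. Trifluoroacetylation of its lithium enolate (LiHMDS, CF3CO2CH2CF3) should give (5E,7S)-7-(tert-butyldimethylsilyloxy)-1,1,1-trifluoro-9-methyldec-5-ene-2,4-dione F4. Diazo transfer with loss of the trifluoroacetyl group (MsN3, Et3N, H2O, MeCN) should give (3E,5S)-1-diazo-5-(tert-butyldimethylsilyloxy)-7-methyloct-3-en-2-one F5. Irradiation of F5 with 25 in CH2Cl2 at room temperature should give vinylketene 26, and the cascade of step 14 (finished by brief warming to 80 °C) then leads through 27, 28 and 29 to 30.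

2. Step 4 (ketene–ethoxyacetylene cycloaddition). The monosubstituted ketene may dimerise faster than it adds to the alkyne, and the amine base may cause β-elimination of silanolate from the acid chloride. The fallback replaces the ketene by a keteniminium ion and ethoxyacetylene by acetylene; it sets out from acid 4 and comes back at cyclobutenone 10, so that 8 and step 5 are bypassed. Acid 4 would be converted through acid chloride 6 with dimethylamine into (3S)-3-(tert-butyldimethylsilyloxy)-N,N,5-trimethylhexanamide F6. Tf2O and 2,4,6-collidine in 1,2-dichloroethane should give N-[(3S)-3-(tert-butyldimethylsilyloxy)-5-methylhex-1-en-1-ylidene]-N-methylmethanaminium triflate F7, which does not dimerise and should add acetylene in a keteniminium–alkyne [2+2] cycloaddition. This gives N-{4-[(1S)-1-(tert-butyldimethylsilyloxy)-3-methylbutyl]cyclobut-2-en-1-ylidene}-N-methylmethanaminium triflate F8, which aqueous NaHCO3 should hydrolyse to 10.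

3. Step 12 (acetylide formation and hydroxymethylation). Paraformaldehyde depolymerises slowly at low temperature, so the lithium acetylide may be protonated on work-up or attacked by excess butyllithium, and lithiation ortho to the benzyloxy group may compete. The fallback introduces the carbon at the ester oxidation level and then reduces it; it sets out from dichlorovinyl ether 21 and comes back at propargylic alcohol 24. Acetylide 23, made as in step 12, would be trapped at −78 °C with ethyl chloroformate, a soluble and fast electrophile, to give ethyl 3-{2-(benzyloxy)-4-methyl-6-[(tert-butyldimethylsilyloxy)methyl]phenoxy}prop-2-ynoate F9. i-Bu2AlH in CH2Cl2 at −78 °C should then reduce F9 to 24.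

**Further compounds**

F1 | step 14 | methyl (2S)-2-(tert-butyldimethylsilyloxy)-4-methylpentanoate | COC(=O)[C@@H](O[Si](C)(C)C(C)(C)C)CC(C)C
F2 | step 14 | (2S)-2-(tert-butyldimethylsilyloxy)-4-methylpentanal | O=C[C@@H](O[Si](C)(C)C(C)(C)C)CC(C)C
F3 | step 14 | (3E,5S)-5-(tert-butyldimethylsilyloxy)-7-methyloct-3-en-2-one | CC(=O)/C=C/[C@@H](O[Si](C)(C)C(C)(C)C)CC(C)C
F4 | step 14 | (5E,7S)-7-(tert-butyldimethylsilyloxy)-1,1,1-trifluoro-9-methyldec-5-ene-2,4-dione | FC(F)(F)C(=O)CC(=O)/C=C/[C@@H](O[Si](C)(C)C(C)(C)C)CC(C)C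
F5 | step 14 | (3E,5S)-1-diazo-5-(tert-butyldimethylsilyloxy)-7-methyloct-3-en-2-one | [N-]=[N+]=CC(=O)/C=C/[C@@H](O[Si](C)(C)C(C)(C)C)CC(C)C
F6 | step 4 | (3S)-3-(tert-butyldimethylsilyloxy)-N,N,5-trimethylhexanamide | CN(C)C(=O)C[C@@H](O[Si](C)(C)C(C)(C)C)CC(C)C
F7 | step 4 | N-[(3S)-3-(tert-butyldimethylsilyloxy)-5-methylhex-1-en-1-ylidene]-N-methylmethanaminium triflate | C[N+](C)=C=C[C@@H](O[Si](C)(C)C(C)(C)C)CC(C)C.[O-]S(=O)(=O)C(F)(F)F
F8 | step 4 | N-{4-[(1S)-1-(tert-butyldimethylsilyloxy)-3-methylbutyl]cyclobut-2-en-1-ylidene}-N-methylmethanaminium triflate | C[N+](C)=C1C=CC1[C@@H](O[Si](C)(C)C(C)(C)C)CC(C)C.[O-]S(=O)(=O)C(F)(F)F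
F9 | step 12 | ethyl 3-{2-(benzyloxy)-4-methyl-6-[(tert-butyldimethylsilyloxy)methyl]phenoxy}prop-2-ynoate | CCOC(=O)C#COc1c(OCc2ccccc2)cc(C)cc1CO[Si](C)(C)C(C)(C)C
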